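The vessel is closed and stirred, and the electrophile leaves it by more than one road. I want one number that follows the loss before I know the split.

| flask | electrophile | nucleophile | remark | time |
|---|---|---|---|---|
| north | 0.30 M | 1.2 equiv | run made earlier |  |
| south-east | 0.40 M | 1.2 equiv | run made earlier |  |
| birch | 0.20 M | 2.40 equiv |  | 6.0 min |
| alder | 0.20 M | 1.20 equiv |  | 6.0 min |

- north (time / s: electrophile / %, target / %): 30.0: 84, 8; 60.0: 68, 7; 90.0: 66, 10; 120: 57, 7
- south-east (time / s: electrophile / %, target / %): 10.0: 94, 3; 25.0: 80, 7; 50.0: 70, 8; 120: 54, 6

(scatter of a reading: 1.5 percentage points)

- percentages count the electrophile that a species holds: one homo dimer counts as two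
- the earlier runs were read with a standard deviation of 1.5 percentage points
- what may be going on: electrophile + nucleophile -> acid set free + target; nucleophile + acid set free <-> protonated nucleophile; 2 electrophile -> homo dimer; nucleophile + target -> over-reaction product

- part of the electrophile that has reacted at the end, birch
- part of the electrophile that has reacted at the end, alder
- what raising the equivalents of nucleophile from its lowest to its highest value here does to the part of the electrophile that has reacted (changes below 5 percentage points count as none) (it rises / no change / it falls)

First, the main step by itself. The first target reading of the north run gives a main-step constant of 0.00741 M⁻¹ s⁻¹. In alder, constant times equivalents times concentration times time is 0.640. I take the part reacted as that number over the number plus one, so 39.0%.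

The runs lose more. Their last readings, read as second-order loss, give 0.0210 M⁻¹ s⁻¹ for north and 0.0177 M⁻¹ s⁻¹ for south-east. Their mean 0.0194 M⁻¹ s⁻¹ is my second-order loss constant: a lumped rate constant, electrophile loss over its concentration squared, at this nucleophile ratio. I give the remainder, 0.0105 M⁻¹ s⁻¹, to the homo dimer.

Then the rest. Each electrophile through the main step costs up to 3 nucleophile, counting acid binding and over-reaction, and the constant, read at 1.2 equiv, already holds them. So alder has the number 1.39 and 58.2% reacted.

Birch needs the main term scaled to its equivalents. That gives 0.0282 M⁻¹ s⁻¹ and 67.0% reacted. I go round once more. At the full 3, I reckon that answer spends 1.27 equivalents, so nucleophile per electrophile ends near 3.44. The mean ratio 2.92 gives 0.0321 M⁻¹ s⁻¹ and 69.8%. The rise of 12 percentage points exceeds the margin.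

The forecast says 72% (63% to 82%) for birch and 60% (52% to 68%) for alder, and it rises: “Stepping through 360 s at 0.20 M gives about 60% at 1.2 equiv and about 72% at 2.4 equiv”. My figures are lower, but inside its ranges.

The flask gives 73.8% for birch and 60.2% for alder, and it rises, by 14 points. Alder holds 7.24% as target at 6.00 min, and the constant counts loss, not destination.

    electrophile + nucleophile → acid set free + target (k = 0.00985 M⁻¹ s⁻¹)
    nucleophile + acid set free ⇌ protonated nucleophile, settled at all times (K = 120 M⁻¹)
    2 electrophile → homo dimer (k = 0.00517 M⁻¹ s⁻¹)
    nucleophile + target → over-reaction product (k = 0.0689 M⁻¹ s⁻¹)

Run to 60.0 min, the constant gives alder 93.3%; the flask gives 92.8%. For alder's neighbour at 0.34 M of electrophile, equivalents and time held, the constant gives 70.3%, and the computed result is 70.9%.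

Readings and results were generated by integration for substances that don't exist; the scatter is artificial.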